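**Plan**
1. Retrosynthesis: cut C11–C12 (α-sulfonyl carbanion + (2E,6E)-farnesyl bromide); take C8–OH back to a C7=C8 alkene and C11–OH back to an exocyclic C9=C11 methylene; cut ring A at C1–C2 (aldol) and at the two C4–CH3 bonds (enolate methylation); last, cut C5–C6 and C9–C10 (Diels–Alder).
2. Forward: ring B first, by [4+2] addition of 3-methylpenta-1,2,4-triene (C6–C9, C11 and the C8 methyl) to an acyclic (E)-enal (C1, C10, C5, with C2–C4 as a masked acetonyl arm); ring A second, by aldol condensation; the C16 chain last.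
3. Enabling feature: ring B is a cyclohexene retron (the C8 carbinol is a hydrated C7=C8). Its C5–C10 edge is an (E)-alkene while ring A is still open, so the trans ring fusion is built in. The allene carbon keeps C9 trigonal, so no endo/exo question arises next to the quaternary C10.
4. Stereochemistry: C5 and C10 come from suprafacial addition to the (E)-enal under a chiral oxazaborolidinium catalyst (absolute control). C9, C8 and C3 follow by reagent approach anti to the axial 10β-methyl (hydroboration, epoxidation/hydride, ketone reduction). The alkene geometry is bought with farnesyl bromide.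
5. Helpers: dioxolane (masked C3 ketone); the C3 carbonyl (drives ring A closure and C4 methylation, ends as the 3-OH); phenylsulfonyl at C11 (removed in the last step).

Key step: step 5

Assumption: the (S)-oxazaborolidinium salt is taken to expose the C2-Re/C3-Si face of enal 4 (the (R)-salt is used if the sense proves opposite), and either geometric isomer of enynol 5 serves because its alkene geometry is lost in 7.

Locants C1–C12 below follow drimane/polypodane numbering of the target.

**Step 1**
Reactants: 1 ethyl (2-methyl-1,3-dioxolan-2-yl)acetate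
Product: 2 (2-methyl-1,3-dioxolan-2-yl)acetaldehyde
Conditions: i-Bu2AlH (1.05 equiv), CH2Cl2, −78 °C; aqueous sodium potassium tartrate
Reagents that add atoms: none
Why: Low-temperature partial reduction of an ester by i-Bu2AlH stops at the tetrahedral aluminate, which gives the aldehyde on work-up; no stereocentre is formed.

**Step 2**
Reactants: 2 (2-methyl-1,3-dioxolan-2-yl)acetaldehyde; 3 2-(triphenyl-λ5-phosphanylidene)propanal
Product: 4 (2E)-2-methyl-4-(2-methyl-1,3-dioxolan-2-yl)but-2-enal
Conditions: toluene, 90 °C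
Reagents that add atoms: none
Why: Wittig olefination with a stabilised ylide should give the (E)-trisubstituted enal, placing the formyl group (future C1) trans to the masked acetonyl arm (future C4), as the later trans ring fusion requires.

**Step 3**
Reactants: 5 (2E)-3-methylpent-2-en-4-yn-1-ol
Product: 6 (3E)-5-chloro-3-methylpent-3-en-1-yne
Conditions: PPh3, CCl4, CH2Cl2, 0 °C → rt
Reagents that add atoms: tetrachloromethane, ClC(Cl)(Cl)Cl
Why: Appel chlorination replaces the primary allylic hydroxyl by chloride through SN2 displacement of the oxyphosphonium leaving group; no stereocentre is formed.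

**Step 4**
Reactants: 6 (3E)-5-chloro-3-methylpent-3-en-1-yne
Product: 7 3-methylpenta-1,2,4-triene
Conditions: Zn(Cu), n-BuOH, 70 °C, product distilled from the mixture
Reagents that add atoms: none
Why: Reductive 1,5-transposition: the organozinc formed at the allylic terminus is protonated at the remote acetylenic carbon, the classical route from 5-halopent-3-en-1-ynes to vinylallenes; the alkene geometry of 6 is lost.

**Step 5**
Reactants: 4 (2E)-2-methyl-4-(2-methyl-1,3-dioxolan-2-yl)but-2-enal; 7 3-methylpenta-1,2,4-triene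
Product: 8 (1S,6S)-1,3-dimethyl-2-methylidene-6-[(2-methyl-1,3-dioxolan-2-yl)methyl]cyclohex-3-ene-1-carbaldehyde
Conditions: (S)-3,3-diphenyl-1-(2-methylphenyl)tetrahydro-1H,3H-pyrrolo[1,2-c][1,3,2]oxazaborole (20 mol %), HNTf2 (18 mol %), 7 (3 equiv), CH2Cl2, −78 → −40 °C
Reagents that add atoms: none
Why: The protonated oxazaborolidine binds the formyl oxygen of 4 and lowers its LUMO, and the s-cis diene unit C6=C7–C8=C9 of vinylallene 7 adds across C5=C10 in a concerted, asynchronous normal-demand Diels–Alder reaction in which C5–C6 bonding runs ahead of C9–C10 bonding. The closest known reaction types are the oxazaborolidinium-catalysed Diels–Alder reactions of 2-substituted enals with acyclic dienes and the "ortho"-selective cycloadditions of vinylallenes. Ring B is closed as a six-membered carbocycle in a [4+2] mode, suprafacial on both partners, leaving C7=C8 endocyclic and C9=C11 exocyclic. C5 and C10 are set relative to each other by stereospecific syn addition to the (E)-alkene, so that C1 and C4 are trans on ring B and the later ring fusion is trans; they are set absolutely by the catalyst, which screens one face of the bound enal so that the diene should add to the C2-Re/C3-Si face. The step needs regioselectivity, which should come from the larger HOMO coefficient and free access at the vinyl terminus C6 (bonding to the β-carbon C5) and from the small sp-hybridised C9 bonding to the quaternary-to-be C10; endo/exo selectivity is not needed because C9 stays trigonal. The transoid diene of 8 cannot add a second dienophile.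

**Step 6**
Reactants: 8 (1S,6S)-1,3-dimethyl-2-methylidene-6-[(2-methyl-1,3-dioxolan-2-yl)methyl]cyclohex-3-ene-1-carbaldehyde
Product: 10 13,14-dinordrima-1,7,9(11)-trien-3-one, via keto aldehyde 9 (not isolated)
Conditions: pyridinium p-toluenesulfonate, acetone/H2O, 50 °C; then KOH, MeOH, 50 °C
Reagents that add atoms: water, O
Why: Acid-catalysed acetal hydrolysis frees the methyl ketone, whose methyl carbon (C2) then closes ring A onto the non-enolisable aldehyde (C1) by base-mediated intramolecular aldol condensation, the trans disposition of the two arms giving the trans-fused enone.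

**Step 7**
Reactants: 10 13,14-dinordrima-1,7,9(11)-trien-3-one
Product: 12 drima-1,7,9(11)-trien-3-one, via monomethyl enone 11 (not isolated)
Conditions: KOt-Bu (3 equiv), MeI (6 equiv), t-BuOH/THF, 0 °C → rt
Reagents that add atoms: iodomethane, CI
Why: Exhaustive enolate C-methylation at C4, the only enolisable position of the enone (C10 is quaternary, C2 is vinylic), installs the geminal dimethyl group; no stereocentre results.

**Step 8**
Reactants: 12 drima-1,7,9(11)-trien-3-one
Product: 13 drima-7,9(11)-dien-3-one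
Conditions: [(Ph3P)CuH]6 (0.4 equiv), H2O (2 equiv), benzene/THF, rt
Reagents that add atoms: none
Why: Copper hydride conjugate reduction delivers hydride to the β-carbon (C1) of the enone chemoselectively and leaves the electron-rich diene untouched; no stereocentre is formed.

**Step 9**
Reactants: 13 drima-7,9(11)-dien-3-one
Product: 14 drima-7,9(11)-dien-3β-ol
Conditions: NaBH4, MeOH, 0 °C
Reagents that add atoms: none
Why: Hydride reduction of the 4,4-dimethyl-3-ketone: the axial 4β- and 10β-methyl groups screen the β-face, so hydride should enter from the α-face and give the equatorial 3β-alcohol.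

**Step 10**
Reactants: 14 drima-7,9(11)-dien-3β-ol
Product: 16 drim-7-ene-3β,11-diol, via alkylborane 15 (not isolated)
Conditions: 9-borabicyclo[3.3.1]nonane (2.5 equiv), THF, 0 °C → rt; then NaOH, H2O2, 0 °C
Reagents that add atoms: hydrogen peroxide, OO
Why: Hydroboration–oxidation: the bulky borane adds anti-Markovnikov to the 1,1-disubstituted terminus of the diene from the α-face, opposite the axial 10β-methyl, so C9 receives its hydrogen on the α-face and C11 ends β (equatorial).

**Step 11**
Reactants: 16 drim-7-ene-3β,11-diol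
Product: 17 11-(phenylsulfanyl)drim-7-en-3β-ol
Conditions: PhSSPh, n-Bu3P, pyridine, 60 °C
Reagents that add atoms: diphenyl disulfide, c1ccccc1SSc1ccccc1
Why: Redox condensation (Hata thioetherification) activates the primary hydroxyl as an oxyphosphonium ion that thiolate displaces by SN2, the hindered secondary 3-OH being inert; no stereocentre is touched.

**Step 12**
Reactants: 17 11-(phenylsulfanyl)drim-7-en-3β-ol
Product: 19 7α,8α-epoxy-11-(phenylsulfonyl)driman-3β-ol, via alkene sulfone 18 (not isolated)
Conditions: mCPBA (3.3 equiv), NaHCO3, CH2Cl2, 0 °C → rt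
Reagents that add atoms: 3-chloroperoxybenzoic acid, OOC(=O)c1cccc(Cl)c1
Why: Peracid oxidation takes sulfur to the sulfone and then epoxidises the trisubstituted C7=C8 bond (Prilezhaev reaction) from the α-face, the β-face being screened by the 10β-methyl and the C9 side arm.

**Step 13**
Reactants: 19 7α,8α-epoxy-11-(phenylsulfonyl)driman-3β-ol
Product: 20 11-(phenylsulfonyl)drimane-3β,8α-diol
Conditions: LiBHEt3 (4 equiv), THF, 0 → 40 °C
Reagents that add atoms: none
Why: Hydride opens the trisubstituted epoxide by SN2 attack at the secondary carbon C7, so the C8–O bond and its α-configuration are kept and the tertiary 8α-alcohol results; the sulfone is inert to LiBHEt3.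

**Step 14**
Reactants: 20 11-(phenylsulfonyl)drimane-3β,8α-diol; 21 (2E,6E)-farnesyl bromide
Product: 22 11-(phenylsulfonyl)-8α-hydroxypolypoda-13E,17E,21-trien-3β-ol
Conditions: n-BuLi (3.1 equiv), THF/HMPA, −78 °C; then 21 (1.2 equiv), −78 → −30 °C
Reagents that add atoms: none
Why: Alkylation of the α-sulfonyl carbanion (Julia-type sulfone alkylation) at the primary allylic carbon of the bromide (SN2) forms C11–C12 without touching the (E)-alkenes, the two lithium alkoxides being far less nucleophilic; the new C11 centre is inconsequential because it is destroyed in step 15.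

**Step 15**
Reactants: 22 11-(phenylsulfonyl)-8α-hydroxypolypoda-13E,17E,21-trien-3β-ol
Product: 23 8α-hydroxypolypoda-13E,17E,21-trien-3β-ol
Conditions: Na/Hg (6%), Na2HPO4, MeOH/THF, −20 °C
Reagents that add atoms: none
Why: Dissolving-metal reductive desulfonylation cleaves the C11–S bond by electron transfer and protonation, leaving the isolated trisubstituted alkenes and all five stereocentres intact.

**Compound list**
1 | ethyl (2-methyl-1,3-dioxolan-2-yl)acetate | CCOC(=O)CC1(C)OCCO1 | starting material
2 | (2-methyl-1,3-dioxolan-2-yl)acetaldehyde | O=CCC1(C)OCCO1 | intermediate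
3 | 2-(triphenyl-λ5-phosphanylidene)propanal | CC(C=O)=P(c1ccccc1)(c1ccccc1)c1ccccc1 | starting material
4 | (2E)-2-methyl-4-(2-methyl-1,3-dioxolan-2-yl)but-2-enal | O=C/C(C)=C/CC1(C)OCCO1 | intermediate
5 | (2E)-3-methylpent-2-en-4-yn-1-ol | C#C/C(C)=C/CO | starting material
6 | (3E)-5-chloro-3-methylpent-3-en-1-yne | C#C/C(C)=C/CCl | intermediate
7 | 3-methylpenta-1,2,4-triene | C=C=C(C)C=C | intermediate
8 | (1S,6S)-1,3-dimethyl-2-methylidene-6-[(2-methyl-1,3-dioxolan-2-yl)methyl]cyclohex-3-ene-1-carbaldehyde | C=C1[C@@](C)(C=O)[C@H](CC2(C)OCCO2)CC=C1C | intermediate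
9 | (1S,6S)-1,3-dimethyl-2-methylidene-6-(2-oxopropyl)cyclohex-3-ene-1-carbaldehyde (keto aldehyde) | C=C1[C@@](C)(C=O)[C@H](CC(C)=O)CC=C1C | intermediate
10 | 13,14-dinordrima-1,7,9(11)-trien-3-one (5α-H, 10β-CH3) | C=C1[C@@]2(C)C=CC(=O)C[C@@H]2CC=C1C | intermediate
11 | 14-nordrima-1,7,9(11)-trien-3-one (monomethyl enone, both C4 epimers) | C=C1[C@@]2(C)C=CC(=O)C(C)[C@@H]2CC=C1C | intermediate
12 | drima-1,7,9(11)-trien-3-one | C=C1[C@@]2(C)C=CC(=O)C(C)(C)[C@@H]2CC=C1C | intermediate
13 | drima-7,9(11)-dien-3-one | C=C1[C@@]2(C)CCC(=O)C(C)(C)[C@@H]2CC=C1C | intermediate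
14 | drima-7,9(11)-dien-3β-ol | C=C1[C@@]2(C)CC[C@H](O)C(C)(C)[C@@H]2CC=C1C | intermediate
15 | 11-(9-borabicyclo[3.3.1]nonan-9-yl)drim-7-en-3β-ol (alkylborane) | C12CCCC(CCC1)B2C[C@@H]3[C@@]4(C)CC[C@H](O)C(C)(C)[C@@H]4CC=C3C | intermediate
16 | drim-7-ene-3β,11-diol | OC[C@@H]1[C@@]2(C)CC[C@H](O)C(C)(C)[C@@H]2CC=C1C | intermediate
17 | 11-(phenylsulfanyl)drim-7-en-3β-ol | c1ccccc1SC[C@@H]1[C@@]2(C)CC[C@H](O)C(C)(C)[C@@H]2CC=C1C | intermediate
18 | 11-(phenylsulfonyl)drim-7-en-3β-ol (alkene sulfone) | O=S(=O)(c1ccccc1)C[C@@H]1[C@@]2(C)CC[C@H](O)C(C)(C)[C@@H]2CC=C1C | intermediate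
19 | 7α,8α-epoxy-11-(phenylsulfonyl)driman-3β-ol | O=S(=O)(c1ccccc1)C[C@@H]1[C@@]2(C)CC[C@H](O)C(C)(C)[C@@H]2C[C@H]3O[C@@]13C | intermediate
20 | 11-(phenylsulfonyl)drimane-3β,8α-diol | O=S(=O)(c1ccccc1)C[C@@H]1[C@@]2(C)CC[C@H](O)C(C)(C)[C@@H]2CC[C@@]1(C)O | intermediate
21 | (2E,6E)-farnesyl bromide | CC(C)=CCC/C(C)=C/CC/C(C)=C/CBr | starting material
22 | 11-(phenylsulfonyl)-8α-hydroxypolypoda-13E,17E,21-trien-3β-ol (both C11 epimers) | CC(C)=CCC/C(C)=C/CC/C(C)=C/CC(S(=O)(=O)c1ccccc1)[C@@H]1[C@@]2(C)CC[C@H](O)C(C)(C)[C@@H]2CC[C@@]1(C)O | intermediate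
23 | 8α-hydroxypolypoda-13E,17E,21-trien-3β-ol | CC(C)=CCC/C(C)=C/CC/C(C)=C/CC[C@@H]1[C@@]2(C)CC[C@H](O)C(C)(C)[C@@H]2CC[C@@]1(C)O | target

**Step count**
Total: 15 steps. Longest linear sequence: 13 steps (steps 1, 2 and 5–15).

**Steps most likely to fail**

Step 5. The diene may add with the reverse orientation (the 3-methyl group outweighing the allene terminus), bond too slowly at the congested α-carbon, or be discriminated poorly between the two enal faces. The fallback sets out from 4 and returns at 14. Enal 4 is combined, under the same oxazaborolidinium catalysis, with (1E)-2-methyl-1-[(triisopropylsilyl)oxy]buta-1,3-diene F1 (from (E)-2-methylbut-2-enal, i-Pr3SiOTf, Et3N). Its 1-oxygen substituent dictates the "ortho" orientation and raises the reactivity, giving the C9-silyloxy cycloadduct F2. Acetal hydrolysis and aldol condensation as in step 6 give 9α-[(triisopropylsilyl)oxy]-11,13,14-trinordrima-1,7-dien-3-one F3. Methylation as in step 7 gives 9α-[(triisopropylsilyl)oxy]-11-nordrima-1,7-dien-3-one F4. Conjugate reduction as in step 8 gives 9α-[(triisopropylsilyl)oxy]-11-nordrim-7-en-3-one F5, and NaBH4 gives 9α-[(triisopropylsilyl)oxy]-11-nordrim-7-en-3β-ol F6. Bu4NF frees 11-nordrim-7-ene-3β,9α-diol F7, MnO2 oxidises only its allylic hydroxyl to 3β-hydroxy-11-nordrim-7-en-9-one F8, and Wittig methylenation (Ph3P=CH2) of F8 delivers 14.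

Step 14. The hindered trilithio species may alkylate incompletely at carbon, alkylate at oxygen, or merely be protonated. The fallback sets out from 16 and returns at 23, forming C12–C13 by sp3–sp2 coupling instead. The primary alcohol of 16 is oxidised selectively (TEMPO, PhI(OAc)2) to 3β-hydroxydrim-7-en-11-al F9, which is methylenated at once (Ph3P=CH2, −78 °C) to 11-methylidenedrim-7-en-3β-ol F10. mCPBA (1 equiv) epoxidises the trisubstituted alkene to 7α,8α-epoxy-11-methylidenedriman-3β-ol F11, and LiBHEt3 gives 11-methylidenedrimane-3β,8α-diol F12. Hydroboration of the vinyl group with 9-borabicyclo[3.3.1]nonane gives the alkylborane F13 (not isolated). This is coupled (PdCl2(dppf), AsPh3, Cs2CO3, DMF/H2O) with (1E,5E)-1-iodo-2,6,10-trimethylundeca-1,5,9-triene F14, made from the corresponding terminal alkyne by Cp2ZrCl2-catalysed carboalumination with Me3Al and iodination, to give 23.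

Step 13. Hydride may attack the wrong epoxide carbon, or the epoxide may open by base to an allylic alcohol. The fallback sets out from 17 and returns at 20, avoiding the epoxide. Sulfur alone is oxidised (H2O2, (NH4)6Mo7O24) to the alkene sulfone 18, now isolated. The C7=C8 bond is then hydrated directly by hydrogen-atom-transfer (Mukaiyama) hydration (Co(acac)2, PhSiH3, O2, i-PrOH), the tertiary C8 radical being trapped by O2 from the α-face. No new compound arises (F0).

**Further compounds**
F1 | step 5 | (1E)-2-methyl-1-[(triisopropylsilyl)oxy]buta-1,3-diene | C=C/C(C)=C/O[Si](C(C)C)(C(C)C)C(C)C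
F2 | step 5 | 1,3-dimethyl-6-[(2-methyl-1,3-dioxolan-2-yl)methyl]-2-[(triisopropylsilyl)oxy]cyclohex-3-ene-1-carbaldehyde (formyl and silyloxy cis, formyl and dioxolanylmethyl trans) | CC1=CC[C@@H](CC2(C)OCCO2)[C@](C)(C=O)[C@@H]1O[Si](C(C)C)(C(C)C)C(C)C
F3 | step 5 | 9α-[(triisopropylsilyl)oxy]-11,13,14-trinordrima-1,7-dien-3-one | CC1=CC[C@H]2CC(=O)C=C[C@]2(C)[C@@H]1O[Si](C(C)C)(C(C)C)C(C)C
F4 | step 5 | 9α-[(triisopropylsilyl)oxy]-11-nordrima-1,7-dien-3-one | CC1=CC[C@H]2C(C)(C)C(=O)C=C[C@]2(C)[C@@H]1O[Si](C(C)C)(C(C)C)C(C)C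
F5 | step 5 | 9α-[(triisopropylsilyl)oxy]-11-nordrim-7-en-3-one | CC1=CC[C@H]2C(C)(C)C(=O)CC[C@]2(C)[C@@H]1O[Si](C(C)C)(C(C)C)C(C)C
F6 | step 5 | 9α-[(triisopropylsilyl)oxy]-11-nordrim-7-en-3β-ol | CC1=CC[C@H]2C(C)(C)[C@@H](O)CC[C@]2(C)[C@@H]1O[Si](C(C)C)(C(C)C)C(C)C
F7 | step 5 | 11-nordrim-7-ene-3β,9α-diol | CC1=CC[C@H]2C(C)(C)[C@@H](O)CC[C@]2(C)[C@@H]1O
F8 | step 5 | 3β-hydroxy-11-nordrim-7-en-9-one | CC1=CC[C@H]2C(C)(C)[C@@H](O)CC[C@]2(C)C1=O
F9 | step 14 | 3β-hydroxydrim-7-en-11-al | O=C[C@@H]1[C@@]2(C)CC[C@H](O)C(C)(C)[C@@H]2CC=C1C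
F10 | step 14 | 11-methylidenedrim-7-en-3β-ol | C=C[C@@H]1[C@@]2(C)CC[C@H](O)C(C)(C)[C@@H]2CC=C1C
F11 | step 14 | 7α,8α-epoxy-11-methylidenedriman-3β-ol | C=C[C@@H]1[C@@]2(C)CC[C@H](O)C(C)(C)[C@@H]2C[C@H]3O[C@@]13C
F12 | step 14 | 11-methylidenedrimane-3β,8α-diol | C=C[C@@H]1[C@@]2(C)CC[C@H](O)C(C)(C)[C@@H]2CC[C@@]1(C)O
F13 | step 14 | 11-[(9-borabicyclo[3.3.1]nonan-9-yl)methyl]drimane-3β,8α-diol | C12CCCC(CCC1)B2CC[C@@H]1[C@@]2(C)CC[C@H](O)C(C)(C)[C@@H]2CC[C@@]1(C)O
F14 | step 14 | (1E,5E)-1-iodo-2,6,10-trimethylundeca-1,5,9-triene | CC(C)=CCC/C(C)=C/CC/C(C)=C/I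
F0 | step 13 | none | none
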